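Ring A is numbered C-1 (hexanoyl), C-2 (OH), C-3 (H), C-4 (OMe), C-5 (bridge carbon), C-6 (OH). The route exploits the ortho pair of acyl group at C-1 and hydroxyl at C-6: both the C-1–acyl and C-6–O bonds are cut together, so that a C-1/C-6 aryne takes up hexanoic acid across its C–O bond and sets the acyl group between the two oxygenated carbons, the new hydroxyl beside C-5, in one operation. The precursor is the ortho-silyl aryl triflate of a ring-A propanoate (OMe at C-4, MOM ether at C-2). Ring B is then built on the propanoate by Claisen coupling with an enantioenriched α-methyl-α-prenyl acetoacetate, Dieckmann closure and C-butanoylation.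

Key step: step 7

Assumption (configuration): the quaternary carbon of ring B is (R) in the tautomer given; the same spatial arrangement is (S) in the acyclic compounds 23 and 26, because the CIP ranking of the two carbonyl substituents changes.

Assumption (step 11): with HMPA on lithium, the L-valine-derived lithioenamine is taken to be alkylated on the face that gives (S)-23; if the sense proves opposite, the THF regime or the D-auxiliary gives the same compound.

Step 1
Reactants: 1 5-methoxyresorcinol; 2 acrylic acid
Product: 3 7-hydroxy-5-methoxychroman-2-one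
Conditions: Amberlyst-15 (sulfonic acid resin), toluene, reflux, Dean–Stark; chromatography
Reagents that add atoms: none
Why: Acid-catalysed Friedel–Crafts conjugate addition (hydroarylation) of the electron-rich ring to acrylic acid followed by lactonisation; attack at either of the two equivalent carbons flanked by OH and OMe leads to 3, and the isomeric lactone from attack between the two hydroxyls should be removed here.

Step 2
Reactants: 3 7-hydroxy-5-methoxychroman-2-one
Product: 4 5-methoxy-7-(methoxymethoxy)chroman-2-one
Conditions: MOMCl, i-Pr2NEt, CH2Cl2, 0 °C to rt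
Reagents that add atoms: chloromethyl methyl ether, COCCl
Why: O-Alkylation (Williamson type) of the only phenol; the aryl lactone tolerates the hindered amine base.

Step 3
Reactants: 4 5-methoxy-7-(methoxymethoxy)chroman-2-one
Product: 5 8-bromo-5-methoxy-7-(methoxymethoxy)chroman-2-one
Conditions: NBS (1.0 equiv), MeCN, 0 °C
Reagents that add atoms: N-bromosuccinimide, O=C1CCC(=O)N1Br
Why: Electrophilic aromatic bromination; C-8 is para to the methoxy group and ortho to the MOM ether, whereas C-6 lies between two ether groups and is para only to the weakly donating acylated ring oxygen, so substitution should go to C-8.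

Step 4
Reactants: 5 8-bromo-5-methoxy-7-(methoxymethoxy)chroman-2-one
Product: 6 methyl 3-[3-bromo-2-hydroxy-6-methoxy-4-(methoxymethoxy)phenyl]propanoate
Conditions: NaOMe (1.2 equiv), MeOH, 0 °C; AcOH quench at 0 °C
Reagents that add atoms: methanol (as sodium methoxide), CO
Why: Transesterification (alkoxide ring opening) of the aryl lactone; the phenoxide formed is a much weaker base than methoxide, so the open hydroxy ester is favoured, and the cold neutral quench avoids relactonisation.

Step 5
Reactants: 6 methyl 3-[3-bromo-2-hydroxy-6-methoxy-4-(methoxymethoxy)phenyl]propanoate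
Product: 7 methyl 3-[3-bromo-6-methoxy-4-(methoxymethoxy)-2-(trimethylsilyloxy)phenyl]propanoate
Conditions: TMSCl, Et3N, CH2Cl2, 0 °C; filtered, concentrated, used crude
Reagents that add atoms: chlorotrimethylsilane, C[Si](C)(C)Cl
Why: O-Silylation of the phenol under mild, non-heating conditions that do not drive lactonisation; the silyl ether is the migrating-group donor for the next step.

Step 6
Reactants: 7 methyl 3-[3-bromo-6-methoxy-4-(methoxymethoxy)-2-(trimethylsilyloxy)phenyl]propanoate
Product: 10 methyl 3-[6-methoxy-4-(methoxymethoxy)-2-(trifluoromethylsulfonyloxy)-3-(trimethylsilyl)phenyl]propanoate, via aryllithium 8 (not isolated), via lithium silylphenoxide 9 (not isolated)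
Conditions: n-BuLi (1.05 equiv), THF/Et2O, −100 °C; then Tf2O, −100 to −40 °C
Reagents that add atoms: trifluoromethanesulfonic anhydride, O=S(=O)(OS(=O)(=O)C(F)(F)F)C(F)(F)F
Why: Bromine–lithium exchange, which at −100 °C should outrun addition to the methyl ester, is followed at once by the intramolecular anionic 1,3-O→C silyl shift (retro-Brook rearrangement), and the resulting hindered phenoxide is triflated in the same flask.

Step 7
Reactants: 10 methyl 3-[6-methoxy-4-(methoxymethoxy)-2-(trifluoromethylsulfonyloxy)-3-(trimethylsilyl)phenyl]propanoate; 11 hexanoic acid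
Product: 14 methyl 3-[3-hexanoyl-2-hydroxy-6-methoxy-4-(methoxymethoxy)phenyl]propanoate, via aryne 12 (not isolated), via aryl cesium ester 13 (not isolated)
Conditions: 11 (1.2 equiv), CsF (4 equiv), anhydrous THF, 125 °C, sealed tube
Reagents that add atoms: none
Why: Fluoride attacks silicon and the aryl anion expels triflate (1,2-elimination) to give aryne 12 with the triple bond between C-1 and C-6 (target numbering); cesium hexanoate adds through oxygen at C-6, and the C-1 carbanion 13 attacks the new ester carbonyl through a four-membered benzoxetene alkoxide that opens to the ortho-acyl phenoxide, so the aryl–oxygen and aryl–acyl bonds form in one operation. The closest known reaction type is the fluoride-induced insertion of arynes from ortho-silylaryl triflates into the C–O bond of carboxylic acids, which gives ortho-hydroxyaryl ketones. No ring of the target is closed (the four-membered ring is transient) and no stereocentre is formed. The step needs one direction of addition: the inductively withdrawing MOM-oxy group at C-2 polarises the aryne so that the nucleophile enters at the distal carbon C-6 and the charge develops at C-1 next to oxygen, which should outweigh the modest steric bias of the side chain on C-5. Acyl capture must also outrun protonation of 13, which the high temperature and the anhydrous, carboxylate-rich medium should favour.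

Step 8
Reactants: 14 methyl 3-[3-hexanoyl-2-hydroxy-6-methoxy-4-(methoxymethoxy)phenyl]propanoate
Product: 15 methyl 3-[3-hexanoyl-6-methoxy-2,4-bis(methoxymethoxy)phenyl]propanoate
Conditions: MOMCl, i-Pr2NEt, CH2Cl2, 40 °C
Reagents that add atoms: chloromethyl methyl ether, COCCl
Why: O-Alkylation of the remaining, hydrogen-bonded phenol, the only site acidic enough for the amine base; the ether blocks lactonisation and hemiketal formation in the following steps.

Step 9
Reactants: 15 methyl 3-[3-hexanoyl-6-methoxy-2,4-bis(methoxymethoxy)phenyl]propanoate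
Product: 16 3-[3-hexanoyl-6-methoxy-2,4-bis(methoxymethoxy)phenyl]propanoic acid
Conditions: LiOH, THF/MeOH/H2O, rt; then cold 1 M HCl to pH 3–4
Reagents that add atoms: lithium hydroxide, [Li+].[OH-]
Why: Saponification of the unhindered methyl ester; the hindered aryl ketone and the MOM ethers are inert to aqueous hydroxide and to a brief cold acidification.

Step 10
Reactants: 17 methyl 2-methyl-3-oxobutanoate; 18 tert-butyl L-valinate
Product: 19 tert-butyl N-[(2Z)-4-methoxy-3-methyl-4-oxobut-2-en-2-yl]-L-valinate
Conditions: BF3·OEt2 (cat.), benzene, reflux, Dean–Stark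
Reagents that add atoms: none
Why: Condensation of the ketone with the primary amine gives the hydrogen-bonded Z enamino ester (vinylogous carbamate), the substrate for auxiliary-controlled alkylation.

Step 11
Reactants: 19 tert-butyl N-[(2Z)-4-methoxy-3-methyl-4-oxobut-2-en-2-yl]-L-valinate; 20 prenyl bromide
Product: 23 methyl (2S)-2-acetyl-2,5-dimethylhex-4-enoate, via lithioenamine 21 (not isolated), via ketimine 22 (not isolated)
Conditions: LiN(i-Pr)2 (1.1 equiv), toluene, −78 °C; HMPA (1.0 equiv); 20, −78 to −55 °C; then 10% aq. citric acid, rt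
Reagents that add atoms: water, O
Why: Asymmetric alkylation of an α-alkyl β-keto ester through its chiral lithioenamine; lithium is held by nitrogen and both ester carbonyls in a rigid azaenolate whose faces are differentiated by the valine isopropyl group and the HMPA ligand, so prenyl bromide should set the quaternary (S)-centre by SN2 attack on one face (see assumption), and mild hydrolysis releases the ketone and the auxiliary.

Step 12
Reactants: 16 3-[3-hexanoyl-6-methoxy-2,4-bis(methoxymethoxy)phenyl]propanoic acid; 23 methyl (2S)-2-acetyl-2,5-dimethylhex-4-enoate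
Product: 26 methyl (2S)-7-[3-hexanoyl-6-methoxy-2,4-bis(methoxymethoxy)phenyl]-2-methyl-2-(3-methylbut-2-en-1-yl)-3,5-dioxoheptanoate, via acyl imidazole 24 (not isolated), via lithium enolate 25 (not isolated)
Conditions: 16, CDI (1.1 equiv), THF, rt; separately 23 (2.5 equiv), LiN(i-Pr)2 (2.5 equiv), THF, −78 °C; acyl imidazole solution added, −78 to −40 °C; aq. NH4Cl
Reagents that add atoms: none
Why: Crossed Claisen condensation (C-acylation of a ketone lithium enolate by an acyl imidazole); the acetyl methyl is the only enolisable position of 23 because the other α-carbon is quaternary, the enolate is formed before the ketone-bearing electrophile is added so that the hexanoyl group never meets free amide base, and the quaternary stereocentre cannot epimerise.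

Step 13
Reactants: 26 methyl (2S)-7-[3-hexanoyl-6-methoxy-2,4-bis(methoxymethoxy)phenyl]-2-methyl-2-(3-methylbut-2-en-1-yl)-3,5-dioxoheptanoate
Product: 28 (4R)-6-{[3-hexanoyl-6-methoxy-2,4-bis(methoxymethoxy)phenyl]methyl}-5-hydroxy-4-methyl-4-(3-methylbut-2-en-1-yl)cyclohex-5-ene-1,3-dione, via trilithium trianion 27 (not isolated)
Conditions: LiN(i-Pr)2 (3.5 equiv), THF, −78 to 0 °C; cold 1 M HCl to pH 4
Reagents that add atoms: none
Why: Dieckmann condensation in the form of an intramolecular acylation of a 1,3-diketone polyanion; after the diketone C–H and the spectator hexanoyl α-H, the last equivalent of base removes a γ-proton at the only available site (the CH2 next to the benzylic carbon, the other flank being quaternary), and this most basic carbanion closes the six-membered ring on the methyl ester (6-exo-trig), the acidic trione making the closure irreversible while the hexanoyl enolate has no ring of feasible size to form.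

Step 14
Reactants: 28 (4R)-6-{[3-hexanoyl-6-methoxy-2,4-bis(methoxymethoxy)phenyl]methyl}-5-hydroxy-4-methyl-4-(3-methylbut-2-en-1-yl)cyclohex-5-ene-1,3-dione; 29 butanoic acid
Product: 31 Elaphopilosin B bis(methoxymethyl) ether, via enol butanoate 30 (not isolated)
Conditions: 29 (1.2 equiv), DCC (1.2 equiv), DMAP (1.2 equiv), CH2Cl2, 0 °C to rt
Reagents that add atoms: none
Why: Steglich-type O-acylation of the enolised trione followed by DMAP-mediated O→C acyl transfer, as used for 2-acylcyclohexane-1,3-diones; only the ring carbon that still carries hydrogen between two carbonyls can give a stable, hydrogen-bonded enolised β-triketone, so the butanoyl group should settle there and not on the benzyl-substituted carbon.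

Step 15
Reactants: 31 Elaphopilosin B bis(methoxymethyl) ether
Product: 32 Elaphopilosin B
Conditions: 2 M aq. HCl/MeOH (1:4), rt
Reagents that add atoms: none
Why: Acid-catalysed acetal exchange removes both aryl MOM ethers, which are activated by the ortho acyl group, under conditions dilute and cool enough that the prenyl olefin and the methylene bridge should stay intact.

Compound list
1 | 5-methoxyresorcinol | COc1cc(O)cc(O)c1 | starting material
2 | acrylic acid | OC(=O)C=C | starting material
3 | 7-hydroxy-5-methoxychroman-2-one | COc1cc(O)cc2OC(=O)CCc12 | intermediate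
4 | 5-methoxy-7-(methoxymethoxy)chroman-2-one | COCOc1cc(OC)c2CCC(=O)Oc2c1 | intermediate
5 | 8-bromo-5-methoxy-7-(methoxymethoxy)chroman-2-one | COCOc1cc(OC)c2CCC(=O)Oc2c1Br | intermediate
6 | methyl 3-[3-bromo-2-hydroxy-6-methoxy-4-(methoxymethoxy)phenyl]propanoate | COC(=O)CCc1c(OC)cc(OCOC)c(Br)c1O | intermediate
7 | methyl 3-[3-bromo-6-methoxy-4-(methoxymethoxy)-2-(trimethylsilyloxy)phenyl]propanoate | COC(=O)CCc1c(OC)cc(OCOC)c(Br)c1O[Si](C)(C)C | intermediate
8 | methyl 3-[3-lithio-6-methoxy-4-(methoxymethoxy)-2-(trimethylsilyloxy)phenyl]propanoate (aryllithium, not isolated) | COC(=O)CCc1c(OC)cc(OCOC)c([Li])c1O[Si](C)(C)C | intermediate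
9 | lithium 3-methoxy-2-(3-methoxy-3-oxopropyl)-5-(methoxymethoxy)-6-(trimethylsilyl)phenoxide (not isolated) | COC(=O)CCc1c(OC)cc(OCOC)c([Si](C)(C)C)c1[O-].[Li+] | intermediate
10 | methyl 3-[6-methoxy-4-(methoxymethoxy)-2-(trifluoromethylsulfonyloxy)-3-(trimethylsilyl)phenyl]propanoate (aryne precursor) | COC(=O)CCc1c(OC)cc(OCOC)c([Si](C)(C)C)c1OS(=O)(=O)C(F)(F)F | intermediate
11 | hexanoic acid | CCCCCC(=O)O | starting material
12 | methyl 3-[2,3-didehydro-6-methoxy-4-(methoxymethoxy)phenyl]propanoate (aryne, not isolated) | COC(=O)CCC1=C(OC)C=C(OCOC)C#C1 | intermediate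
13 | methyl 3-[3-cesio-2-(hexanoyloxy)-6-methoxy-4-(methoxymethoxy)phenyl]propanoate (not isolated) | CCCCCC(=O)Oc1c([Cs])c(OCOC)cc(OC)c1CCC(=O)OC | intermediate
14 | methyl 3-[3-hexanoyl-2-hydroxy-6-methoxy-4-(methoxymethoxy)phenyl]propanoate | CCCCCC(=O)c1c(OCOC)cc(OC)c(CCC(=O)OC)c1O | intermediate
15 | methyl 3-[3-hexanoyl-6-methoxy-2,4-bis(methoxymethoxy)phenyl]propanoate | CCCCCC(=O)c1c(OCOC)cc(OC)c(CCC(=O)OC)c1OCOC | intermediate
16 | 3-[3-hexanoyl-6-methoxy-2,4-bis(methoxymethoxy)phenyl]propanoic acid | CCCCCC(=O)c1c(OCOC)cc(OC)c(CCC(=O)O)c1OCOC | intermediate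
17 | methyl 2-methyl-3-oxobutanoate | COC(=O)C(C)C(C)=O | starting material
18 | tert-butyl L-valinate | CC(C)[C@H](N)C(=O)OC(C)(C)C | starting material
19 | tert-butyl N-[(2Z)-4-methoxy-3-methyl-4-oxobut-2-en-2-yl]-L-valinate | COC(=O)/C(C)=C(/C)N[C@@H](C(C)C)C(=O)OC(C)(C)C | intermediate
20 | prenyl bromide | CC(C)=CCBr | starting material
21 | N-lithio derivative of 19 (lithioenamine, not isolated) | COC(=O)/C(C)=C(/C)N([Li])[C@@H](C(C)C)C(=O)OC(C)(C)C | intermediate
22 | tert-butyl N-[(3S)-3-(methoxycarbonyl)-3,6-dimethylhept-5-en-2-ylidene]-L-valinate (ketimine, not isolated) | COC(=O)[C@@](C)(CC=C(C)C)C(C)=N[C@@H](C(C)C)C(=O)OC(C)(C)C | intermediate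
23 | methyl (2S)-2-acetyl-2,5-dimethylhex-4-enoate | COC(=O)[C@@](C)(CC=C(C)C)C(C)=O | intermediate
24 | 1-{3-[3-hexanoyl-6-methoxy-2,4-bis(methoxymethoxy)phenyl]propanoyl}imidazole (not isolated) | CCCCCC(=O)c1c(OCOC)cc(OC)c(CCC(=O)n2ccnc2)c1OCOC | intermediate
25 | lithium (3S)-3-(methoxycarbonyl)-3,6-dimethylhepta-1,5-dien-2-olate (enolate of 23, not isolated) | COC(=O)[C@@](C)(CC=C(C)C)C(=C)O[Li] | intermediate
26 | methyl (2S)-7-[3-hexanoyl-6-methoxy-2,4-bis(methoxymethoxy)phenyl]-2-methyl-2-(3-methylbut-2-en-1-yl)-3,5-dioxoheptanoate | CCCCCC(=O)c1c(OCOC)cc(OC)c(CCC(=O)CC(=O)[C@](C)(CC=C(C)C)C(=O)OC)c1OCOC | intermediate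
27 | trilithium trianion of 26 (hexanoyl enolate plus diketone dienolate, not isolated) | [Li+].[Li+].[Li+].CCCC=C([O-])c1c(OCOC)cc(OC)c(CC=C([O-])C=C([O-])[C@](C)(CC=C(C)C)C(=O)OC)c1OCOC | intermediate
28 | (4R)-6-{[3-hexanoyl-6-methoxy-2,4-bis(methoxymethoxy)phenyl]methyl}-5-hydroxy-4-methyl-4-(3-methylbut-2-en-1-yl)cyclohex-5-ene-1,3-dione (mono-enol of the ring-B trione) | CCCCCC(=O)c1c(OCOC)cc(OC)c(CC2=C(O)[C@@](C)(CC=C(C)C)C(=O)CC2=O)c1OCOC | intermediate
29 | butanoic acid | CCCC(=O)O | starting material
30 | enol butanoate of 28 (O-acyl intermediate, not isolated) | CCCCCC(=O)c1c(OCOC)cc(OC)c(CC2=C(O)[C@@](C)(CC=C(C)C)C(=O)C=C2OC(=O)CCC)c1OCOC | intermediate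
31 | Elaphopilosin B bis(methoxymethyl) ether | CCCCCC(=O)c1c(OCOC)cc(OC)c(CC2=C(O)[C@@](C)(CC=C(C)C)C(O)=C(C(=O)CCC)C2=O)c1OCOC | intermediate
32 | Elaphopilosin B, (R) at the quaternary carbon of ring B | CCCCCC(=O)c1c(O)cc(OC)c(CC2=C(O)[C@@](C)(CC=C(C)C)C(O)=C(C(=O)CCC)C2=O)c1O | target

Total step count: 15. Longest linear sequence: 13 steps (steps 1–9 and 12–15); steps 10–11 form the two-step branch to 23.

Steps most likely to fail

1. Step 7 (aryne insertion). The aryl carbanion may be protonated before it captures the acyl group, leaving the simple O-aryl hexanoate. The carboxylate may also add in the wrong sense, or the product phenoxide may be arylated by remaining aryne. The fallback avoids the aryne and sets out from bromophenol 6, whose bromine already marks the acyl position. Acylation of 6 with hexanoyl chloride (Et3N, cat. DMAP, CH2Cl2) should give methyl 3-[3-bromo-2-(hexanoyloxy)-6-methoxy-4-(methoxymethoxy)phenyl]propanoate F1. Bromine–lithium exchange on F1 (n-BuLi, THF/Et2O, −100 °C) would then trigger the anionic 1,3-O→C acyl shift (anionic ortho-Fries rearrangement of an ortho-bromoaryl ester), and protonation returns the route at 14.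

2. Step 13 (Dieckmann closure). The diketone enolate may be acylated on oxygen to give the six-membered enol lactone, the polyanion may form incompletely, or the non-enolisable keto ester may undergo retro-Claisen cleavage. The fallback masks the diketone as a vinylogous amide, so that only one deprotonation is needed at the reacting unit and O-acylation is impossible. It sets out from 26: condensation with pyrrolidine (cat. AcOH, toluene, 4 Å sieves) at the carbonyl remote from the quaternary carbon should give the pyrrolidine enaminone F3. γ-Lithiation of F3 at the CH2 attached to the enamine carbon (LiN(i-Pr)2, 2.2 equiv, THF, −78 to 0 °C) and Claisen ring closure onto the methyl ester would give the cyclic vinylogous amide F4. Hydrolysis of F4 (aq. NaOH, MeOH/THF, 50 °C, then mild acidification) returns the route at 28.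

3. Step 11 (asymmetric prenylation). Facial selectivity of the lithioenamine may be insufficient or of the opposite sense, and N-alkylation or SN2′ attack of the prenyl halide may compete. The fallback gives up auxiliary control: from 17 and 20, alkylation with K2CO3 in refluxing acetone should give racemic methyl 2-acetyl-2,5-dimethylhex-4-enoate F2. The enantiomers of F2 would be separated by preparative chromatography on a cellulose-carbamate chiral stationary phase, and the (S)-enantiomer is 23, where the route resumes.

Further compounds
F1 | step 7 | methyl 3-[3-bromo-2-(hexanoyloxy)-6-methoxy-4-(methoxymethoxy)phenyl]propanoate | CCCCCC(=O)Oc1c(Br)c(OCOC)cc(OC)c1CCC(=O)OC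
F3 | step 13 | methyl (2S)-7-[3-hexanoyl-6-methoxy-2,4-bis(methoxymethoxy)phenyl]-2-methyl-2-(3-methylbut-2-en-1-yl)-3-oxo-5-(pyrrolidin-1-yl)hept-4-enoate (olefin geometry not fixed) | CCCCCC(=O)c1c(OCOC)cc(OC)c(CCC(=CC(=O)[C@](C)(CC=C(C)C)C(=O)OC)N2CCCC2)c1OCOC
F4 | step 13 | (6R)-4-{[3-hexanoyl-6-methoxy-2,4-bis(methoxymethoxy)phenyl]methyl}-5-hydroxy-6-methyl-6-(3-methylbut-2-en-1-yl)-3-(pyrrolidin-1-yl)cyclohexa-2,4-dien-1-one | CCCCCC(=O)c1c(OCOC)cc(OC)c(CC2=C(O)[C@@](C)(CC=C(C)C)C(=O)C=C2N3CCCC3)c1OCOC
F2 | step 11 | methyl (±)-2-acetyl-2,5-dimethylhex-4-enoate | COC(=O)C(C)(CC=C(C)C)C(C)=O
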